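**Strategy.** Atoms are numbered by their position in the target SMILES. Everything rests on reading quaternary C8, the atom shared by ring A (C8-C9-C11-C14-C36) and ring C that carries both the exocyclic acyl carbon C6 and the ring ketone C9, as the product of a 1,2-acyl shift. In one operation a Lewis acid opens a C6–C8 oxirane at tertiary C8, C9 moves from C6 to C8, the six-membered ring contracts to ring A, C6 becomes an acetyl carbonyl and the C8 stereocentre is fixed. The precursor is a cis-fused cyclohexanone oxide on the lactone-bearing cyclopentane (rings C and D) with C11 silyloxy, C14 acetonyl and a C25 propenyl group as masked C23 carbonyl.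

Key step: step 21

Remark: C23 is carried on C25 as an (E)-prop-1-enyl group and not as an ester, because a 2,2-disubstituted β-keto ester (C27/C23) would be open to retro-Claisen cleavage in the basic steps and because the aldehyde released later closes ring B under mild base; the shift that competes with acyl migration is that of the C6 methyl group.

Step 1
Reactants: 1 2-allyl-2-methylcyclopentane-1,3-dione
Product: 2 (2S,3S)-2-allyl-3-hydroxy-2-methylcyclopentan-1-one
Conditions: baker's yeast (Saccharomyces cerevisiae), sucrose, H2O, 30 °C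
Reagents that add atoms: none
Why: Enzymatic desymmetrising reduction of a prochiral 2,2-disubstituted cyclopentane-1,3-dione, a well-established case, should reduce one enantiotopic carbonyl anti to the allyl group, which fixes quaternary C25 in the absolute sense of the target and places the C27 hydroxyl cis to the allyl group.

Step 2
Reactants: 2 (2S,3S)-2-allyl-3-hydroxy-2-methylcyclopentan-1-one
Product: 3 TBS ether of 2
Conditions: TBSCl, imidazole, DMF, 23 °C
Reagents that add atoms: tert-butyldimethylsilyl chloride, CC(C)(C)[Si](C)(C)Cl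
Why: Standard silylation of a secondary alcohol should block retro-aldol cleavage and oxidation of the carbinol in the next steps without touching a stereocentre.

Step 3
Reactants: 3 TBS ether of 2
Product: 4 (E)-propenyl ketone
Conditions: RuHCl(CO)(PPh3)3 (cat.), toluene, 80 °C
Reagents that add atoms: none
Why: Ruthenium hydride-catalysed alkene isomerisation (hydrometalation and β-hydride elimination) should move the terminal double bond next to the quaternary carbon to give the more stable (E)-propenyl group, whose inner CH is the future C23, while conjugation with the ketone is impossible because C25 bears no hydrogen.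

Step 4
Reactants: 4 (E)-propenyl ketone
Product: 5 4-silyloxy cyclopentenone
Conditions: IBX (2-iodoxybenzoic acid), DMSO/toluene, 70 °C
Reagents that add atoms: none
Why: IBX dehydrogenation of a ketone to the enone can only involve the single α-methylene group, so one enone should result.

Step 5
Reactants: 5 4-silyloxy cyclopentenone
Product: 6 epoxy ketone
Conditions: H2O2 (30%), NaOH (cat.), MeOH, 0 °C
Reagents that add atoms: hydrogen peroxide, OO
Why: Weitz–Scheffer nucleophilic epoxidation of the enone should occur anti to the neighbouring silyloxy group, although this oxirane stereochemistry is erased in step 7.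

Step 6
Reactants: 6 epoxy ketone
Product: 7 transposed allylic alcohol
Conditions: N2H4·H2O, AcOH (cat.), MeOH, 0 → 23 °C
Reagents that add atoms: none
Why: Wharton transposition (hydrazone formation, oxirane opening and loss of N2) should move the oxygen function from C8 to C34 and the double bond to C8=C36, the new carbinol centre being removed in step 7.

Step 7
Reactants: 7 transposed allylic alcohol
Product: 8 transposed enone
Conditions: Dess–Martin periodinane, NaHCO3, CH2Cl2, 23 °C
Reagents that add atoms: none
Why: Oxidation of the secondary allylic alcohol should give the enone with C34 as carbonyl and C36=C8 as the activated double bond needed as dienophile.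

Step 8
Reactants: 8 transposed enone
Product: 9 hydroxy enone
Conditions: HF·pyridine, THF, 0 °C
Reagents that add atoms: none
Why: Fluoride cleavage of the silyl ether under weakly acidic conditions should free the C27 hydroxyl as anchor for the tether without enolising the α-ketol.

Step 9
Reactants: 10 ethyl 2-(2-methyl-1,3-dioxolan-2-yl)acetate
Product: 11 2-(2-methyl-1,3-dioxolan-2-yl)acetaldehyde
Conditions: i-Bu2AlH, CH2Cl2, −78 °C
Reagents that add atoms: none
Why: Partial reduction of an ester stops at the aldehyde because the tetrahedral aluminium hemiacetal is stable at low temperature, and the dioxolane carries the masked C16 ketone.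

Step 10
Reactants: 12 pentan-3-one; 11 2-(2-methyl-1,3-dioxolan-2-yl)acetaldehyde
Product: 14 (E)-4-methyl-6-(2-methyl-1,3-dioxolan-2-yl)hex-4-en-3-one, via aldol acetate 13 (not isolated)
Conditions: LiN(i-Pr)2, THF, −78 °C; 11; Ac2O, −78 → 0 °C; DBU, 23 °C
Reagents that add atoms: none
Why: Directed aldol addition of the lithium enolate, acetylation of the aldolate in the flask and E1cB elimination should give the thermodynamically preferred (E)-trisubstituted enone that supplies C5, C6, C9, C11 with its methyl, C14 and the masked acetonyl chain.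

Step 11
Reactants: 9 hydroxy enone; 14 (E)-4-methyl-6-(2-methyl-1,3-dioxolan-2-yl)hex-4-en-3-one
Product: 16 silyl acetal-tethered triene, via chlorosilyl dienol ether 15 (not isolated)
Conditions: 14, LiN(SiMe3)2, THF, −78 °C; i-Pr2SiCl2; then 9, imidazole, DMF, 0 → 23 °C
Reagents that add atoms: dichlorodiisopropylsilane, CC(C)[Si](Cl)(Cl)C(C)C
Why: Kinetic α′-deprotonation should give the (Z)-dienolate, whose O-silylation and substitution of the second chloride by the C27 hydroxyl build a temporary silyl acetal that ties the 2-silyloxy diene to the lower face of the cyclopentenone without forming a stereocentre.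

Step 12
Reactants: 16 silyl acetal-tethered triene
Product: 17 Diels–Alder adduct
Conditions: toluene, BHT, 150 °C (sealed tube)
Reagents that add atoms: none
Why: Thermal silicon-tethered intramolecular Diels–Alder reaction (type 2) of the 2-silyloxy diene with the cyclopentenone should form C6–C8 and C14–C36, the tether from the C27 oxygen allowing only the endo approach to the face cis to the propenyl group, so that H8, H36 and H14 become cis, the C14 side chain is cis to C34 and the C9=C11 silyl enol ether is placed regiospecifically.

Step 13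
Reactants: 17 Diels–Alder adduct; 18 propanoic anhydride
Product: 20 C34 propanoate, via lithium C34 alkoxide 19 (not isolated)
Conditions: MeLi, CeCl3, THF, −78 °C; then 18, DMAP, −78 → 23 °C
Reagents that add atoms: methyllithium, [Li]C
Why: Organocerium addition to the enolisable C34 ketone should occur from the convex face, opposite to the fused six-membered ring and the siloxane bridge, which places the C34 methyl up and the oxygen down, and acylation of the alkoxide in the same flask installs the future C29–C31 unit of ring D.

Step 14
Reactants: 20 C34 propanoate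
Product: 22 C11,C27-diol ketone, via bridged silyloxy ketone 21 (not isolated)
Conditions: dimethyldioxirane, acetone/CH2Cl2, −78 → −30 °C; then HF·pyridine, THF, 0 °C
Reagents that add atoms: dimethyldioxirane, CC1(C)OO1
Why: Rubottom oxidation should epoxidise the strained silyl enol ether on the face opposite to the C14 side chain and ring C, so that after silyl migration and fluoride cleavage the tertiary C11 hydroxyl is trans to the C14 substituent and the C27 hydroxyl is free.

Step 15
Reactants: 22 C11,C27-diol ketone
Product: 23 C27 ketone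
Conditions: Dess–Martin periodinane, NaHCO3, CH2Cl2, 0 → 23 °C
Reagents that add atoms: none
Why: Oxidation of the only secondary alcohol should give the non-enolisable C27 ketone next to the C34 propanoate, the tertiary C11 alcohol being inert.

Step 16
Reactants: 23 C27 ketone
Product: 24 C11 silyl ether
Conditions: TBSOTf, 2,6-lutidine, CH2Cl2, 0 °C
Reagents that add atoms: tert-butyldimethylsilyl trifluoromethanesulfonate, CC(C)(C)[Si](C)(C)OS(=O)(=O)C(F)(F)F
Why: The reactive silyl triflate should silylate the only free hydroxyl, the hindered tertiary α-ketol at C11, which protects it against α-ketol rearrangement and Lewis acid complexation in the key step.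

Step 17
Reactants: 24 C11 silyl ether
Product: 25 C6=C8 enone
Conditions: IBX, DMSO/fluorobenzene, 75 °C
Reagents that add atoms: none
Why: IBX dehydrogenation of the C9 ketone, which can enolise only towards C6, should give the tetrasubstituted C6=C8 enone, aromatisation being impossible because C11 is quaternary.

Step 18
Reactants: 25 C6=C8 enone
Product: 26 C6–C8 oxirane
Conditions: t-BuOOH, BnNMe3OH (cat.), THF, 0 °C
Reagents that add atoms: tert-butyl hydroperoxide, CC(C)(C)OO
Why: In this Weitz–Scheffer epoxidation the peroxide anion should attack C8 from the convex face, syn to H36 and the C25 methyl and away from ring C, the propenyl group and the C14 chain, which sets C6 and C8 of the oxirane.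

Step 19
Reactants: 26 C6–C8 oxirane
Product: 27 hydroxy lactone
Conditions: LiN(i-Pr)2, THF, −78 °C; AcOH
Reagents that add atoms: none
Why: Intramolecular aldol addition of the lithium (E)-enolate of the propanoate, the only enolisable position, to the adjacent C27 ketone must give the cis-fused five-membered lactone with C27–OH up, and the (E)-enolate reacting with its ester carbon turned away from ring C should place the C29 methyl on the concave face, cis to C25.

Step 20
Reactants: 27 hydroxy lactone
Product: 28 epoxy ketone precursor
Conditions: PPTS, acetone/H2O, 45 °C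
Reagents that add atoms: water, O
Why: Mild acid-catalysed hydrolysis of the dioxolane should release the acetonyl ketone without opening the oxirane, the silyl ether or the lactone.

Step 21
Reactants: 28 epoxy ketone precursor
Product: 29 rearranged acetyl diketone
Conditions: BF3·OEt2, CH2Cl2, −78 → −20 °C
Reagents that add atoms: none
Why: BF3 binds the oxirane oxygen and the C8–O bond ionises, because C8 is tertiary and β to the ketone whereas a cation at C6 would sit next to the carbonyl, and as it breaks the acyl carbon C9 shifts from C6 to C8 on the face opposite to the leaving oxygen while the C6–O bond becomes the acetyl carbonyl. The closest known reaction is the boron trifluoride-induced rearrangement of 2,3-epoxycyclohexanones to 2-acylcyclopentanones. Ring A (C8-C9-C11-C14-C36) is closed by ring contraction, a suprafacial 1,2-shift through an acyl-bridged three-centre transition state, not by an end-to-end cyclisation. The new stereocentre C8 is formed with inversion at the oxirane carbon, so it is controlled by the oxirane configuration from step 18 and by the need of ring A to stay cis-fused to ring C (C9 down, acetyl up). The step needs cleavage of C8–O and not C6–O, and migration of C9 and not of the C6 methyl group (which would give a 1,2-diketone without ring contraction); the β-cation preference of epoxy ketones and the high migratory aptitude of acyl groups should secure both. Capture of the cation by fluoride, by the C27 hydroxyl or by the acetonyl carbonyl is limited by the fast intramolecular shift at low temperature in a non-coordinating solvent.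

Step 22
Reactants: 29 rearranged acetyl diketone
Product: 31 ring B aldol, via C23 aldehyde 30 (not isolated)
Conditions: O3, CH2Cl2, −78 °C; PPh3; then DBU (cat.), 0 °C
Reagents that add atoms: ozone, [O-][O+]=O
Why: Ozonolysis cleaves the only C=C bond to the aldehyde C23, and base-mediated intramolecular aldol addition should occur through C15 because only this carbon closes a six-membered ring (the acetyl group lies on the opposite face and C18 would need an eight-membered ring), the new centres C15 and C23 being removed in step 23.

Step 23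
Reactants: 31 ring B aldol
Product: 32 ring B diketone enol
Conditions: Dess–Martin periodinane, CH2Cl2, 23 °C
Reagents that add atoms: none
Why: Oxidation of the secondary C23 carbinol should give the 2-acetyl-1,3-dicarbonyl unit, which rests as the hydrogen-bonded exocyclic enol of the target, the tertiary C27 hydroxyl being inert.

Step 24
Reactants: 32 ring B diketone enol; 33 (E)-but-2-enal
Product: 34 C19 mono-aldol adduct
Conditions: LiN(i-Pr)2 (4.2 equiv), THF, −78 → −30 °C; 33 (1.0 equiv), −78 °C; AcOH
Reagents that add atoms: none
Why: In this aldol addition through a polyanion the last-formed and most basic carbanion, the terminal carbon C18 of the β-diketone dianion, should add 1,2 to the single equivalent of enal faster than the less basic C5 methyl ketone enolate (the regiochemistry typical of 1,3-dicarbonyl dianions), while the C27 alkoxide shields the lactone α-position and the new carbinol centre C19 is lost in step 26.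

Step 25
Reactants: 34 C19 mono-aldol adduct; 33 (E)-but-2-enal
Product: 35 bis-aldol adduct
Conditions: LiN(i-Pr)2 (4.2 equiv), THF, −78 °C; 33 (1.2 equiv), −78 °C; AcOH
Reagents that add atoms: none
Why: Once the enol, the C27 hydroxyl and the C19 hydroxyl are deprotonated, the fourth equivalent of base should form the kinetic lithium enolate of the C6 methyl ketone at C5, the most acidic remaining C–H position, and its directed aldol 1,2-addition to the enal at −78 °C, where lithium aldolates do not revert, gives the C4 carbinol, which is also lost in step 26.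

Step 26
Reactants: 35 bis-aldol adduct
Product: 36 silyl-protected target
Conditions: p-TsOH·H2O (cat.), benzene, 45 °C
Reagents that add atoms: none
Why: Acid-catalysed dehydration of the two allylic β-hydroxy ketones should give the conjugated sorbyl units as the thermodynamically preferred (E,E) isomers.

Step 27
Reactants: 36 silyl-protected target
Product: 37 target CNP0231466.1
Conditions: HF·pyridine, THF, 0 → 23 °C
Reagents that add atoms: none
Why: Fluoride cleavage of the tertiary silyl ether under weakly acidic conditions should release the C11 hydroxyl without touching the dienones, the enol or the lactone.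

**Compound list**

1 | 2-allyl-2-methylcyclopentane-1,3-dione | C=CCC1(C)C(=O)CCC1=O | starting material
2 | (2S,3S)-2-allyl-3-hydroxy-2-methylcyclopentan-1-one (OH cis to allyl) | O=C1CC[C@H](O)[C@]1(C)CC=C | intermediate
3 | (2S,3S)-2-allyl-3-[(tert-butyldimethylsilyl)oxy]-2-methylcyclopentan-1-one | O=C1CC[C@H](O[Si](C)(C)C(C)(C)C)[C@]1(C)CC=C | intermediate
4 | (2S,3S)-3-[(tert-butyldimethylsilyl)oxy]-2-methyl-2-[(E)-prop-1-enyl]cyclopentan-1-one | O=C1CC[C@H](O[Si](C)(C)C(C)(C)C)[C@]1(C)/C=C/C | intermediate
5 | 4-[(tert-butyldimethylsilyl)oxy]-5-methyl-5-[(E)-prop-1-enyl]cyclopent-2-en-1-one (silyloxy cis to propenyl) | O=C1C=C[C@H](O[Si](C)(C)C(C)(C)C)[C@]1(C)/C=C/C | intermediate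
6 | 2,3-epoxide of 5 (oxirane trans to the silyloxy group) | O=C1[C@H]2O[C@H]2[C@H](O[Si](C)(C)C(C)(C)C)[C@]1(C)/C=C/C | intermediate
7 | 5-[(tert-butyldimethylsilyl)oxy]-4-methyl-4-[(E)-prop-1-enyl]cyclopent-2-en-1-ol (OH trans to silyloxy) | C1=C[C@@H](O)[C@H](O[Si](C)(C)C(C)(C)C)[C@]1(C)/C=C/C | intermediate
8 | 5-[(tert-butyldimethylsilyl)oxy]-4-methyl-4-[(E)-prop-1-enyl]cyclopent-2-en-1-one (silyloxy cis to propenyl) | O=C1C=C[C@@](C)(/C=C/C)[C@H]1O[Si](C)(C)C(C)(C)C | intermediate
9 | 5-hydroxy-4-methyl-4-[(E)-prop-1-enyl]cyclopent-2-en-1-one (OH cis to propenyl; C34 ketone, C36=C8, C25, C27) | O=C1C=C[C@@](C)(/C=C/C)[C@H]1O | intermediate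
10 | ethyl 2-(2-methyl-1,3-dioxolan-2-yl)acetate | CCOC(=O)CC1(C)OCCO1 | starting material
11 | 2-(2-methyl-1,3-dioxolan-2-yl)acetaldehyde | O=CCC1(C)OCCO1 | intermediate
12 | pentan-3-one | CCC(=O)CC | starting material
13 | 5-acetoxy-4-methyl-6-(2-methyl-1,3-dioxolan-2-yl)hexan-3-one (diastereomer mixture) | CCC(=O)C(C)C(OC(C)=O)CC1(C)OCCO1 | intermediate
14 | (E)-4-methyl-6-(2-methyl-1,3-dioxolan-2-yl)hex-4-en-3-one | CCC(=O)/C(C)=C/CC1(C)OCCO1 | intermediate
15 | chloro(diisopropyl)silyl (Z)-dienol ether of 14 | C/C=C(\O[Si](Cl)(C(C)C)C(C)C)/C(C)=C/CC1(C)OCCO1 | intermediate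
16 | diisopropylsilyl acetal joining the (Z)-dienol oxygen of 14 to the C27 oxygen of 9 | C/C=C(\O[Si](C(C)C)(C(C)C)O[C@H]1C(=O)C=C[C@@]1(C)/C=C/C)/C(C)=C/CC2(C)OCCO2 | intermediate
17 | Diels–Alder adduct: cis-fused hexahydroindenone (C34 ketone) with C9=C11 silyl enol ether bridged by O–Si(i-Pr)2–O to C27; H6, H8, H14, H36 cis | C[C@@H]1C2=C(C)[C@H](CC3(C)OCCO3)[C@@H]4C(=O)[C@H](O[Si](C(C)C)(C(C)C)O2)[C@](C)(/C=C/C)[C@H]14 | intermediate
18 | propanoic anhydride | CCC(=O)OC(=O)CC | starting material
19 | lithium C34 alkoxide from methyl addition to 17 (C34 methyl up) | C[C@@H]1C2=C(C)[C@H](CC3(C)OCCO3)[C@@H]4[C@](C)([O-])[C@H](O[Si](C(C)C)(C(C)C)O2)[C@](C)(/C=C/C)[C@H]14.[Li+] | intermediate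
20 | C34 propanoate of the methyl adduct of 17 | C[C@@H]1C2=C(C)[C@H](CC3(C)OCCO3)[C@@H]4[C@](C)(OC(=O)CC)[C@H](O[Si](C(C)C)(C(C)C)O2)[C@](C)(/C=C/C)[C@H]14 | intermediate
21 | C9 ketone with the diisopropylsilylene bridging O11 and O27 | C[C@@H]1C(=O)[C@@](C)(O[Si]5(C(C)C)C(C)C)[C@H](CC2(C)OCCO2)[C@@H]3[C@](C)(OC(=O)CC)[C@H](O5)[C@](C)(/C=C/C)[C@H]13 | intermediate
22 | C9 ketone with free C11 and C27 hydroxyls (C11–OH trans to the C14 chain) | C[C@@H]1C(=O)[C@@](C)(O)[C@H](CC2(C)OCCO2)[C@@H]3[C@](C)(OC(=O)CC)[C@H](O)[C@](C)(/C=C/C)[C@H]13 | intermediate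
23 | C9,C27-diketone with free C11 hydroxyl | C[C@@H]1C(=O)[C@@](C)(O)[C@H](CC2(C)OCCO2)[C@@H]3[C@](C)(OC(=O)CC)C(=O)[C@](C)(/C=C/C)[C@H]13 | intermediate
24 | C11 tert-butyldimethylsilyl ether of 23 | C[C@@H]1C(=O)[C@@](C)(O[Si](C)(C)C(C)(C)C)[C@H](CC2(C)OCCO2)[C@@H]3[C@](C)(OC(=O)CC)C(=O)[C@](C)(/C=C/C)[C@H]13 | intermediate
25 | C6=C8 enone from 24 | CC1=C2[C@@](C)(/C=C/C)C(=O)[C@@](C)(OC(=O)CC)[C@H]2[C@@H](CC3(C)OCCO3)[C@](C)(O[Si](C)(C)C(C)(C)C)C1=O | intermediate
26 | C6–C8 oxirane of 25 (oxirane oxygen on the face of H36) | O=C1[C@@](C)(O[Si](C)(C)C(C)(C)C)[C@H](CC5(C)OCCO5)[C@H]2[C@]3(O[C@@]13C)[C@@](C)(/C=C/C)C(=O)[C@@]2(C)OC(=O)CC | intermediate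
27 | hydroxy lactone (ring D closed, C27–OH up, C29 methyl cis to C25), side chain still as dioxolane | O=C1[C@@](C)(O[Si](C)(C)C(C)(C)C)[C@H](CC5(C)OCCO5)[C@H]2[C@]3(O[C@@]13C)[C@@](C)(/C=C/C)[C@@]4(O)[C@@H](C)C(=O)O[C@@]24C | intermediate
28 | key-step precursor: 6-5 cis-fused 2,3-epoxy ketone on the lactone-bearing cyclopentane; C11 OTBS, C14 acetonyl, C25 methyl and (E)-propenyl, C27 OH | O=C1[C@@](C)(O[Si](C)(C)C(C)(C)C)[C@H](CC(C)=O)[C@H]2[C@]3(O[C@@]13C)[C@@](C)(/C=C/C)[C@@]4(O)[C@@H](C)C(=O)O[C@@]24C | intermediate
29 | key-step product: cis-bicyclo[3.3.0]octane lactone with acetyl C6 and ketone C9 on quaternary C8 | CC(=O)[C@]12C(=O)[C@@](C)(O[Si](C)(C)C(C)(C)C)[C@H](CC(C)=O)[C@@H]2[C@]3(C)OC(=O)[C@H](C)[C@]3(O)[C@]1(C)/C=C/C | intermediate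
30 | C23 aldehyde from 29 | CC(=O)[C@]12C(=O)[C@@](C)(O[Si](C)(C)C(C)(C)C)[C@H](CC(C)=O)[C@@H]2[C@]3(C)OC(=O)[C@H](C)[C@]3(O)[C@]1(C)C=O | intermediate
31 | ring B aldol: C23 carbinol, C15 acetyl (mixture at C15 and C23) | CC(=O)[C@]12C(=O)[C@@](C)(O[Si](C)(C)C(C)(C)C)[C@@H]3C(C(C)=O)C(O)[C@@]1(C)[C@@]1(O)[C@@H](C)C(=O)O[C@@]1(C)[C@@H]32 | intermediate
32 | ring B diketone as exocyclic enol, C8 acetyl, C11 OTBS | CC(=O)[C@]12C(=O)[C@@](C)(O[Si](C)(C)C(C)(C)C)[C@@H]3\C(=C(O)/C)C(=O)[C@@]1(C)[C@@]1(O)[C@@H](C)C(=O)O[C@@]1(C)[C@@H]32 | intermediate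
33 | (E)-but-2-enal | C/C=C/C=O | starting material
34 | C19 mono-aldol adduct (carbinol at C19, mixture; C8 acetyl unchanged) | CC(=O)[C@]12C(=O)[C@@](C)(O[Si](C)(C)C(C)(C)C)[C@@H]3\C(=C(O)/CC(O)/C=C/C)C(=O)[C@@]1(C)[C@@]1(O)[C@@H](C)C(=O)O[C@@]1(C)[C@@H]32 | intermediate
35 | bis-aldol adduct (carbinols at C4 and C19, mixture) | C/C=C/C(O)CC(=O)[C@]12C(=O)[C@@](C)(O[Si](C)(C)C(C)(C)C)[C@@H]3\C(=C(O)/CC(O)/C=C/C)C(=O)[C@@]1(C)[C@@]1(O)[C@@H](C)C(=O)O[C@@]1(C)[C@@H]32 | intermediate
36 | C11 tert-butyldimethylsilyl ether of the target | C/C=C/C=C/C(=O)[C@]12C(=O)[C@@](C)(O[Si](C)(C)C(C)(C)C)[C@@H]3\C(=C(O)/C=C/C=C/C)C(=O)[C@@]1(C)[C@@]1(O)[C@@H](C)C(=O)O[C@@]1(C)[C@@H]32 | intermediate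
37 | CNP0231466.1 | C/C=C/C=C/C(=O)[C@]12C(=O)[C@@](C)(O)[C@@H]3\C(=C(O)/C=C/C=C/C)C(=O)[C@@]1(C)[C@@]1(O)[C@@H](C)C(=O)O[C@@]1(C)[C@@H]32 | target

**Step count and risks**

Total step count: 27. Longest linear sequence: 25 steps (steps 1–8 and 11–27); steps 9–10 form a two-step branch.

Steps most likely to fail:

1. Step 21. The developing C8 cation may be captured by the neighbouring acetonyl carbonyl or by fluoride, or the silyl ether may be lost, before the acyl group shifts. The fallback sets out from 28: MgBr2·OEt2 in ether at 0 °C opens the oxirane at the tertiary carbon to the trans bromohydrin F1 (C8–Br, C6–OH), and halophilic activation with AgBF4 in CH2Cl2 at −40 °C then triggers a semipinacol acyl shift in which only the cis-fused ring A can form. It comes back to the route at 29.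

2. Step 12. The cycloaddition may stall because the bond between the hindered termini C6 and C8 forms too slowly, or the silyl acetal may be cleaved at the temperature needed. The fallback sets out from 9 and 14 and uses a one-carbon acetal tether. Paraformaldehyde and Me3SiCl convert 9 into the chloromethyl ether F2. O-alkylation of the potassium enolate of 14 (KN(SiMe3)2, 18-crown-6, THF, −78 °C) gives the enol acetal triene F3, which tolerates 180 °C or Me2AlCl catalysis and should cyclise to the acetal-bridged adduct F4. MeLi/CeCl3 and then 18, as in step 13, give the propanoate F5. Dimethyldioxirane followed by aqueous work-up, with loss of formaldehyde, comes back to the route at 22.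

3. Step 24. The single equivalent of enal may be shared between the C18 dianion terminus and the C5 enolate, deprotonation to the polyanion may be incomplete, the diacyl centre C8 may undergo retro-Claisen cleavage, or the carbanions may add to the enal in conjugate fashion. The fallback sets out from 32 and replaces both aldol additions: Me3SiOTf and Et3N convert both methyl ketone units and the C27 hydroxyl into silyl derivatives, giving the tetrakis(trimethylsilyl) compound F6 with a 1,3-bis(silyloxy)diene. TiCl4-mediated Mukaiyama aldol additions of its two terminal carbons to two equivalents of 33 at −78 °C and acidic work-up come back to the route at 35.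

**Further compounds**

F1 | step 21 | trans bromohydrin of 28 (C8 bromide, C6 hydroxyl) | O=C1[C@@](C)(O[Si](C)(C)C(C)(C)C)[C@H](CC(C)=O)[C@H]2[C@@]([C@@]1(C)O)(Br)[C@@](C)(/C=C/C)[C@@]3(O)[C@@H](C)C(=O)O[C@@]23C
F2 | step 12 | chloromethyl ether of 9 | ClCO[C@H]1C(=O)C=C[C@@]1(C)/C=C/C
F3 | step 12 | enol acetal triene (methylene acetal tether) | C/C=C(\OCO[C@H]1C(=O)C=C[C@@]1(C)/C=C/C)/C(C)=C/CC2(C)OCCO2
F4 | step 12 | acetal-bridged Diels–Alder adduct | C[C@@H]1C2=C(C)[C@H](CC3(C)OCCO3)[C@@H]4C(=O)[C@H](OCO2)[C@](C)(/C=C/C)[C@H]14
F5 | step 12 | C34 propanoate of the methyl adduct of F4 | C[C@@H]1C2=C(C)[C@H](CC3(C)OCCO3)[C@@H]4[C@](C)(OC(=O)CC)[C@H](OCO2)[C@](C)(/C=C/C)[C@H]14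
F6 | step 24 | tetrakis(trimethylsilyl) derivative of 32 | C=C(O[Si](C)(C)C)[C@]12C(=O)[C@@](C)(O[Si](C)(C)C(C)(C)C)[C@@H]3C(C(=C)O[Si](C)(C)C)=C(O[Si](C)(C)C)[C@@]1(C)[C@@]1(O[Si](C)(C)C)[C@@H](C)C(=O)O[C@@]1(C)[C@@H]32
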